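I started from the late end of this flask: long after the charge has gone in, how much catalyst can still go round?

substrate 20 mM; coupling partner 1.50 equiv; free catalyst 2 mol%; impurity 0.25 mM

    substrate + free catalyst ⇌ catalyst intermediate A (K1 = 2100 L mol⁻¹, k1 = 70.4 L mol⁻¹ s⁻¹)
    coupling partner + catalyst intermediate A → catalyst intermediate B (k2 = 32.3 L mol⁻¹ s⁻¹)
    catalyst intermediate B → released group + catalyst intermediate C (k3 = 2.10 s⁻¹)
    catalyst intermediate C ⇌ free catalyst + product (K4 = 0.0073 M, k4 = 8.59 s⁻¹)
    free catalyst + impurity → spent catalyst (k5 = 49300 L mol⁻¹ s⁻¹)

- the form that holds most of the catalyst when 30% of the substrate are converted (catalyst intermediate C / catalyst intermediate A / catalyst intermediate B / spent catalyst / free catalyst)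
- its share of the catalyst then
- apparent order in free catalyst when 30% of the substrate are converted (percent change of the rate of making product for one percent more free catalyst charged)

First I took the main round alone, the first four steps without the impurity. Every step in it goes in proportion to one form of the catalyst, and those forms merely pass into each other. So at a given conversion the rate of making product keeps in step with the catalyst charged, an order of one.

Then I added the poison, starting at the early end. At the start, substrate takes up free catalyst at 0.11 of the rate at which impurity does, which is slower, so free catalyst goes mostly to the impurity, and each free catalyst leaving the round meets the same choice. The catalyst charged, 0.400 mM, is more than the impurity charged, 0.25 mM, so the impurity is the limiting reagent of this side reaction and gives out first.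

Joining the two ends, the round runs on 0.150 mM, the working catalyst, which is the catalyst charged less the impurity charged. Spent catalyst then holds 62.5% of the catalyst, more than the working catalyst can hold in any form. The impurity stays the same when more catalyst is charged, so the whole addition is working catalyst, and the order becomes the catalyst charged over the working catalyst, 2.67.

The back steps came last. At 30% conversion, product returns catalyst intermediate C at 7.06 s⁻¹ per free catalyst, which shifts catalyst among the working forms. It leaves the working catalyst, and so both my numbers, as they were.

The forecast named spent catalyst, at 62.5%, with an order of 2.67, on the ground that “all the impurity is consumed within seconds”. My reckoning gives the same values.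

The flask gave spent catalyst at 62.5%, with an order of 2.7, when it reached that conversion at 119 s. Spent catalyst lies outside the round, so it is no resting state. Already after 4.00 s the impurity stood at 0% of its charge and spent catalyst at 62.5% of the catalyst charged. The rate of making product at 119 s, when 30% of the substrate was converted, was 0.0395 mM s⁻¹, which comes to 0.0987 s⁻¹ per catalyst charged, but to 0.263 s⁻¹ per working catalyst.

The rate constants were drawn at random within sensible limits; the run is a simulation.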